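## Structural features

The target is a germacrane-type sesquiterpene lactone: a ten-membered carbocycle (C1–C10) cis-fused at C6/C7 to an α-methylene-γ-butyrolactone (C11–C13, lactone oxygen on C6). The carbocycle holds a cross-conjugated dienone, C1=C10–C2(=O)–C3=C4, in which both methyl-bearing trisubstituted alkenes are Z (ring-cis). Four contiguous stereocentres follow one another: C5 (S, free allylic carbinol), C6 (R, lactone O–CH), C7 (R, ring-fusion CH) and C8 (S, tiglate carbinol). C8 is separated from the dienone only by the C9 methylene. The fragile groups are the exo-methylene lactone (Michael acceptor, prone to move into the ring), the Z,Z-dienone (isomerisable, doubly electrophilic), the tiglate on a carbon δ to the ketone (1,6-elimination) and the free C5 hydroxyl next to the lactone carbinol. The real difficulty is to close a ten-membered ring that contains two Z enone alkenes while fixing C5 and C6 relative to C8, and then to introduce the exo-methylene with C7–H cis to C6–H. The plan uses two latent identities: C2(=O)–C3H=C4(CH3)–C5 is the oxidised form of a 2,4-disubstituted furan, and the C5(OH)–C6(O) bond is the γ-aldol bond of a butenolide whose C7=C11 alkene can later be transposed to C11=C13.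

## Logic of the disconnections

28 ⇒ 27. The last bonds made are C7–H and the C11=C13 alkene: the alkene is moved back into the lactone ring (C7=C11) and C13 carries a carbonate. The exo-methylene lactone is the most reactive group, so it is unveiled last, and C7 can be created by hydride delivery to a flat carbon from the open face. The gain is one stereocentre less and a robust butenolide. The forward step must put hydride on the more substituted allyl terminus (C7, not C13), on the face away from the carbocycle, and must ionise the primary carbonate faster than the secondary allylic tiglate at C8.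

27 ⇒ 26 ⇒ 25. Only O–C and O–Si bonds at C13 are cut. A leaving group on C13 cannot be present during the basic ring closure (the C6 dienolate would expel it), so C13 stays a silyl ether until then. Desilylation must avoid base (retro-aldol at C5–C6), and the carbonate must go on the primary hydroxyl in the presence of the C5 hydroxyl.

25 ⇒ 24 ⇒ 23 ⇒ 22. The C5–C6 bond is cut as a vinylogous aldol, then the C2 ketone and C5 aldehyde of 24 are folded through 23 into the furan of 22. One aromatic ring thereby supplies both carbonyl oxidation levels and the Z geometry of C3=C4, and 22 has a single stereocentre (C8) and no medium ring. The forward step needs furan-selective oxidation, γ-selective addition of the butenolide, control of C6 by C8 and a favourable equilibrium at C5. The silyl ether and the C8 tiglate are kept in 22: silanolate is a poor leaving group, and acylating C8 after ring closure would compete with C5–OH.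

22 ⇒ 21. The C7=C11 alkene is cut as an intramolecular Horner–Wadsworth–Emmons reaction. The butenolide becomes an acyclic α-acyloxy ketone carrying its own phosphonate. The base must be mild enough not to epimerise C8 (α to the ketone) or expel silanolate from the phosphonate carbanion.

21 ⇒ 19 + 20 and 19 ⇒ 14 + 18. Two ester C–O bonds are cut. The primary C6 hydroxyl of 14 takes the phosphonoacetate first and the secondary C8 hydroxyl takes the tiglate second, so no protecting group is needed. The demand is primary-over-secondary selectivity in the first acylation.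

18 ⇒ 17 ⇒ 16 ⇒ 15. The C11–C12 bond is cut as the carboxylation of an α-phosphonyl carbanion. A commercial two-carbon phosphonate supplies C11, C13 and the oxygen on C13. The carbanion must be trapped before it can eliminate silanolate.

14 ⇒ 13 ⇒ 12 ⇒ 11 + 7, with 11 ⇐ 10 ⇐ 8 + 9. The C8–C9 bond is cut as the alkylation of a chiral dihydroxyacetone azaenolate. C6, C7 and C8 with both oxygens and the C8 configuration arrive in one C–C bond from a three-carbon ketone. The auxiliary must control the face, and 7 must react by direct displacement with its Z alkene intact.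

7 ⇒ 6 ⇒ 5 ⇒ 4 + 2, with 4 ⇐ 3 and 2 ⇒ 1. The C1=C10 alkene is cut as a Z-selective phosphonate olefination, and the furan methyl is cut back to a bromide. Taking the 2,4-pattern from 1 avoids functionalising a 3-alkylfuran directly, where electrophiles prefer the α-carbon next to the alkyl group. The olefination must be Z-selective because this geometry is carried unchanged into the ring.

## Other disconnections considered

Alternative 1: The ten-membered ring is contracted to a six-membered ring by cutting C9–C10 and rejoining C2–C7. Forward, KH with 18-crown-6 would convert a six-membered tertiary propargylic alkoxide into the ring-expanded allenolate by an alkynyl oxy-Cope shift, and protonation at C1 would give the Z,Z-dienone acetonide A1 with an E C7=C8 alkene.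
- In its favour: the ring expansion is unimolecular and needs no high dilution, and it is the more predictable bond-forming event of the two plans.
- Also in its favour: C5 and C6 come as a cis-diol of fixed configuration from the chiral pool, which is better than relying on an aldol equilibrium. The Z geometry of C3=C4 is inherited from the six-membered ring, which equals the furan.
- Against it: A1 lacks C11–C13 and the C8 oxygen. The C7–C11 and C8–O bonds and two stereocentres would have to be added to an isolated E alkene in a flexible ring that already holds the dienone.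
- Also against it: the C1=C10 geometry depends on the protonation of a medium-ring allenolate, and the dienone must survive KH.
- Step economy: the chosen key product is three steps from the target, whereas A1 would need lactone annulation, C8 oxidation, acylation and deprotection, so the route would be clearly longer overall.

Alternative 2: The C8–C9 bond is cut. Forward, BF3·OEt2 would make the terminal methylene C9 of a 2-silyloxydiene add to a C8 aldehyde, restoring the C2 ketone and the C1=C10 alkene and giving the C8 alcohol A2.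
- In its favour: the methylene lactone and C5–C7 are complete before closure, and only tigloylation and desilylation remain (two steps against three, which is better).
- Also in its favour: the Lewis-acid aldol is irreversible and base-free, which is better with respect to elimination and epimerisation.
- Against it: the C1=C10 geometry is created in the key step and Z is not assured, whereas the chosen plan fixes it beforehand.
- Also against it: the C8 aldehyde has an α-proton at C7 that is also γ to the lactone carbonyl, so enolisation would threaten C7 and the exo-methylene. The methylene lactone is a competing acceptor for the silyl dienol ether.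
- On stereocontrol the two plans are equal: C8 here and C5 in the chosen plan both rest on macrocyclic induction.
- Step economy: the open-chain precursor needs the C5–C6–C7 triad and the Z enone from separate asymmetric steps, so the overall length is expected to be similar or greater.

Alternative 3: The C1–C2 and C2–C3 bonds are cut and C2 comes from CO. Forward, Pd2(dba)3 with AsPh3 under CO would add oxidatively to the C3 alkenyl iodide, insert CO, transmetalate with the C1 alkenylstannane and eliminate reductively to the O5-silyl ether A3.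
- In its favour: both Z alkenes, all four stereocentres, the tiglate and the methylene lactone are fixed before closure and carried through with retention, so no equilibrium decides the stereochemistry (better).
- Also in its favour: the conditions are neutral (better), and one deprotection remains after the key step (better).
- Against it: direct, non-carbonylative coupling to a nine-membered diene and oligomerisation would compete, and stoichiometric tin and CO pressure are required.
- Also against it: the fully decorated chain with a Pd–H-sensitive methylene lactone and two Z-alkenyl termini needs a long linear synthesis, likely well beyond the 17 steps of the chosen plan.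
- On ring strain the two plans are equal, since both rely on the Z alkenes to pre-organise the chain.

Key step: step 14

Remark: centres that are destroyed later (the phosphonate α-carbon of 18, 19 and 21 and the bridgeheads of 23) and the C=N geometry of 12 are carried as mixtures and are left unspecified.

## Steps

Step 1
Reactants: 1 4-bromofuran-2-carbaldehyde
Product: 2 4-methylfuran-2-carbaldehyde
Conditions: (MeBO)3, Pd(PPh3)4 (5 mol %), K2CO3, 1,4-dioxane, 100 °C
Reagents that add atoms: trimethylboroxine, CB1OB(C)OB(C)O1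
Why: Suzuki–Miyaura methylation of a heteroaryl bromide; the aldehyde is inert and the 2,4-substitution pattern of the furan is fixed by the starting bromide.

Step 2
Reactants: 2 4-methylfuran-2-carbaldehyde; 3 ethyl 2-[bis(2,2,2-trifluoroethoxy)phosphoryl]propanoate
Product: 5 ethyl (2Z)-2-methyl-3-(4-methylfuran-2-yl)prop-2-enoate, via potassium phosphonate carbanion 4 (not isolated)
Conditions: 3, KN(SiMe3)2, 18-crown-6, THF, −78 °C; then 2, −78 °C
Reagents that add atoms: none
Why: Still–Gennari olefination: the electron-poor trifluoroethyl phosphonate eliminates from the first-formed adduct faster than it equilibrates, which should give the Z trisubstituted enoate and so set the C1=C10 geometry.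

Step 3
Reactants: 5 ethyl (2Z)-2-methyl-3-(4-methylfuran-2-yl)prop-2-enoate
Product: 6 (2Z)-2-methyl-3-(4-methylfuran-2-yl)prop-2-en-1-ol
Conditions: i-Bu2AlH (2.2 equiv), CH2Cl2, −78 °C; aq. potassium sodium tartrate work-up
Reagents that add atoms: none
Why: 1,2-Reduction of an α,β-unsaturated ester to the allylic alcohol with i-Bu2AlH; the alkene geometry is not affected at low temperature.

Step 4
Reactants: 6 (2Z)-2-methyl-3-(4-methylfuran-2-yl)prop-2-en-1-ol
Product: 7 2-[(1Z)-3-bromo-2-methylprop-1-en-1-yl]-4-methylfuran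
Conditions: CBr4, PPh3, CH2Cl2, −30 °C; used at once
Reagents that add atoms: carbon tetrabromide, BrC(Br)(Br)Br
Why: Appel bromination under neutral conditions replaces the primary allylic hydroxyl by direct displacement; low temperature and immediate use limit ionisation of the furan-stabilised allyl system.

Step 5
Reactants: 8 2,2-dimethyl-1,3-dioxan-5-one; 9 (2S)-2-(methoxymethyl)pyrrolidin-1-amine (SAMP)
Product: 10 (2S)-N-(2,2-dimethyl-1,3-dioxan-5-ylidene)-2-(methoxymethyl)pyrrolidin-1-amine
Conditions: benzene, reflux, Dean–Stark trap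
Reagents that add atoms: none
Why: Hydrazone formation from a ketone and a 1,1-disubstituted hydrazine, driven by removal of water.

Step 6
Reactants: 10 (2S)-N-(2,2-dimethyl-1,3-dioxan-5-ylidene)-2-(methoxymethyl)pyrrolidin-1-amine; 7 2-[(1Z)-3-bromo-2-methylprop-1-en-1-yl]-4-methylfuran
Product: 12 (4S)-N-[(2S)-2-(methoxymethyl)pyrrolidin-1-yl]-2,2-dimethyl-4-[(2Z)-2-methyl-3-(4-methylfuran-2-yl)prop-2-en-1-yl]-1,3-dioxan-5-imine, via lithium azaenolate 11 (not isolated)
Conditions: t-BuLi, THF, −78 °C; then 7, −100 °C → −78 °C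
Reagents that add atoms: none
Why: Enders SAMP-hydrazone alkylation: lithium is chelated by the methoxymethyl arm, one face of the azaenolate is shielded and the allylic bromide enters from the other, which sets C8 as S; direct displacement at −100 °C keeps the Z alkene.

Step 7
Reactants: 12 (4S)-N-[(2S)-2-(methoxymethyl)pyrrolidin-1-yl]-2,2-dimethyl-4-[(2Z)-2-methyl-3-(4-methylfuran-2-yl)prop-2-en-1-yl]-1,3-dioxan-5-imine
Product: 13 (4S)-2,2-dimethyl-4-[(2Z)-2-methyl-3-(4-methylfuran-2-yl)prop-2-en-1-yl]-1,3-dioxan-5-one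
Conditions: sat. aq. oxalic acid, Et2O, rt (two phases)
Reagents that add atoms: water, O
Why: Mild two-phase hydrolysis of the hydrazone returns the ketone without racemising the α-alkoxy centre or opening the acetonide, while the acid-sensitive alkenylfuran stays in the ether layer.

Step 8
Reactants: 13 (4S)-2,2-dimethyl-4-[(2Z)-2-methyl-3-(4-methylfuran-2-yl)prop-2-en-1-yl]-1,3-dioxan-5-one
Product: 14 (3S,5Z)-1,3-dihydroxy-5-methyl-6-(4-methylfuran-2-yl)hex-5-en-2-one
Conditions: AcOH/THF/H2O (4:1:1), 40 °C
Reagents that add atoms: none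
Why: Acid hydrolysis of the six-membered acetonide; a weak carboxylic acid suffices for this ketal and should be tolerated by the furan and by the α-hydroxy ketone centre.

Step 9
Reactants: 15 diethyl (2-hydroxyethyl)phosphonate
Product: 16 diethyl (2-{[tert-butyl(dimethyl)silyl]oxy}ethyl)phosphonate
Conditions: TBSCl, imidazole, DMF, rt
Reagents that add atoms: tert-butyl(chloro)dimethylsilane, CC(C)(C)[Si](C)(C)Cl
Why: Standard silylation of a primary alcohol.

Step 10
Reactants: 16 diethyl (2-{[tert-butyl(dimethyl)silyl]oxy}ethyl)phosphonate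
Product: 18 3-{[tert-butyl(dimethyl)silyl]oxy}-2-(diethoxyphosphoryl)propanoic acid, via α-lithiophosphonate 17 (not isolated)
Conditions: n-BuLi, THF, −78 °C; then CO2 (excess), −78 → 0 °C; cold 0.5 M HCl to pH 3
Reagents that add atoms: carbon dioxide, O=C=O
Why: α-Lithiation of a dialkyl alkylphosphonate and carboxylation of the carbanion gives the phosphonoacetic acid; at −78 °C a β-silyloxy group should not be expelled, as is the case for other β-alkoxy phosphonate carbanions.

Step 11
Reactants: 14 (3S,5Z)-1,3-dihydroxy-5-methyl-6-(4-methylfuran-2-yl)hex-5-en-2-one; 18 3-{[tert-butyl(dimethyl)silyl]oxy}-2-(diethoxyphosphoryl)propanoic acid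
Product: 19 (3S,5Z)-3-hydroxy-5-methyl-6-(4-methylfuran-2-yl)-2-oxohex-5-en-1-yl 3-{[tert-butyl(dimethyl)silyl]oxy}-2-(diethoxyphosphoryl)propanoate
Conditions: DCC, DMAP (5 mol %), CH2Cl2, −20 °C → 0 °C
Reagents that add atoms: none
Why: Steglich esterification; the unhindered primary hydroxyl should react well ahead of the secondary one, which is flanked by the ketone and the branched allyl chain.

Step 12
Reactants: 19 (3S,5Z)-3-hydroxy-5-methyl-6-(4-methylfuran-2-yl)-2-oxohex-5-en-1-yl 3-{[tert-butyl(dimethyl)silyl]oxy}-2-(diethoxyphosphoryl)propanoate; 20 (2E)-2-methylbut-2-enoyl chloride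
Product: 21 (3S,5Z)-1-[(3-{[tert-butyl(dimethyl)silyl]oxy}-2-(diethoxyphosphoryl)propanoyl)oxy]-5-methyl-6-(4-methylfuran-2-yl)-2-oxohex-5-en-3-yl (2E)-2-methylbut-2-enoate
Conditions: pyridine, DMAP (cat.), CH2Cl2, 0 °C
Reagents that add atoms: none
Why: Acylation of the remaining secondary alcohol with an acid chloride; the tiglate is the stable E isomer and the C8 centre is not involved.

Step 13
Reactants: 21 (3S,5Z)-1-[(3-{[tert-butyl(dimethyl)silyl]oxy}-2-(diethoxyphosphoryl)propanoyl)oxy]-5-methyl-6-(4-methylfuran-2-yl)-2-oxohex-5-en-3-yl (2E)-2-methylbut-2-enoate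
Product: 22 (1S,3Z)-1-[4-({[tert-butyl(dimethyl)silyl]oxy}methyl)-5-oxo-2,5-dihydrofuran-3-yl]-3-methyl-4-(4-methylfuran-2-yl)but-3-en-1-yl (2E)-2-methylbut-2-enoate
Conditions: LiCl, i-Pr2NEt, MeCN, 0 °C → rt
Reagents that add atoms: none
Why: Intramolecular Horner–Wadsworth–Emmons reaction under Masamune–Roush conditions: the lithium-chelated phosphonate carbanion attacks the neighbouring ketone in a five-membered closure and elimination gives the C7=C11 butenolide; the weak amine base should spare the C8 centre.

Step 14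
Reactants: 22 (1S,3Z)-1-[4-({[tert-butyl(dimethyl)silyl]oxy}methyl)-5-oxo-2,5-dihydrofuran-3-yl]-3-methyl-4-(4-methylfuran-2-yl)but-3-en-1-yl (2E)-2-methylbut-2-enoate
Product: 25 (4S,6Z,9Z,11S,11aR)-3-({[tert-butyl(dimethyl)silyl]oxy}methyl)-11-hydroxy-6,10-dimethyl-2,8-dioxo-2,4,5,8,11,11a-hexahydrocyclodeca[b]furan-4-yl (2E)-2-methylbut-2-enoate, via furan endoperoxide 23 (not isolated), via Z-keto-enal 24 (not isolated)
Conditions: O2, visible light, tetraphenylporphyrin (cat.), CH2Cl2, −78 °C; then Me2S, −78 → 0 °C; then dilution to 1 mM, DBU (0.3 equiv), −20 → 0 °C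
Reagents that add atoms: dioxygen, O=O
Why: Proposed new method: singlet oxygen adds in a [4+2] sense across the two furan α-carbons (the future C2 and C5) of 22 to give endoperoxide 23, Me2S reduces the O–O bond so that the ring opens to the Z-4-oxo-enal 24, and DBU then removes a C6 proton of the butenolide to form an aromatic 2-oxidofuran whose γ-carbon C6 adds to the C5 aldehyde. The closest known reaction types are the photooxygenation of furans to Z-enediones and the amine-mediated direct vinylogous aldol addition of butenolides to aldehydes; joining them into a ten-membered carbocyclisation is the new element. The ring closes in a 10-(enolendo)-exo-trig mode, which is geometrically allowed, and is helped by the two Z alkenes that bend C5 back toward C6 and by working at 1 mM. Chemoselectivity in the oxidation should follow from the much higher reactivity of the electron-rich furan than of the tiglate, the butenolide or the conjugated C1=C10 alkene at −78 °C. Attack through C6 and not C11 is secured because C11 is fully substituted and only γ-attack restores the conjugated lactone. C6 is controlled by C8: allylic strain with the CH2OSi arm on C11 holds C8–H in the butenolide plane, so C9 and the tether lie on the face opposite the tiglate and C5 is delivered to that face, giving 6R from 8S. C5 is set relative to C6 under reversible aldol conditions, and the erythro 5S epimer, with anti C5–O and C6–O bonds and the hydroxyl on the outside of the ring, is expected to accumulate; this equilibrium is the selectivity on which the step depends most.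

Step 15
Reactants: 25 (4S,6Z,9Z,11S,11aR)-3-({[tert-butyl(dimethyl)silyl]oxy}methyl)-11-hydroxy-6,10-dimethyl-2,8-dioxo-2,4,5,8,11,11a-hexahydrocyclodeca[b]furan-4-yl (2E)-2-methylbut-2-enoate
Product: 26 (4S,6Z,9Z,11S,11aR)-11-hydroxy-3-(hydroxymethyl)-6,10-dimethyl-2,8-dioxo-2,4,5,8,11,11a-hexahydrocyclodeca[b]furan-4-yl (2E)-2-methylbut-2-enoate
Conditions: HF·pyridine, pyridine, THF, 0 °C → rt
Reagents that add atoms: none
Why: Fluoride cleavage of the primary silyl ether under slightly acidic conditions, which avoid retro-aldol cleavage of C5–C6 and leave both esters untouched.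

Step 16
Reactants: 26 (4S,6Z,9Z,11S,11aR)-11-hydroxy-3-(hydroxymethyl)-6,10-dimethyl-2,8-dioxo-2,4,5,8,11,11a-hexahydrocyclodeca[b]furan-4-yl (2E)-2-methylbut-2-enoate
Product: 27 (4S,6Z,9Z,11S,11aR)-11-hydroxy-3-{[(methoxycarbonyl)oxy]methyl}-6,10-dimethyl-2,8-dioxo-2,4,5,8,11,11a-hexahydrocyclodeca[b]furan-4-yl (2E)-2-methylbut-2-enoate
Conditions: ClCO2Me, pyridine, CH2Cl2, −20 °C → 0 °C
Reagents that add atoms: methyl chloroformate, COC(=O)Cl
Why: Selective O-acylation: the primary allylic hydroxyl should react ahead of the hindered secondary C5 hydroxyl, and pyridine is too weak a base to deprotonate C6.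

Step 17
Reactants: 27 (4S,6Z,9Z,11S,11aR)-11-hydroxy-3-{[(methoxycarbonyl)oxy]methyl}-6,10-dimethyl-2,8-dioxo-2,4,5,8,11,11a-hexahydrocyclodeca[b]furan-4-yl (2E)-2-methylbut-2-enoate
Product: 28 (3aR,4S,6Z,9Z,11S,11aR)-11-hydroxy-6,10-dimethyl-3-methylidene-2,8-dioxo-2,3,3a,4,5,8,11,11a-octahydrocyclodeca[b]furan-4-yl (2E)-2-methylbut-2-enoate
Conditions: Pd(OAc)2 (10 mol %), PBu3 (20 mol %), HCO2H, Et3N, THF, rt → 40 °C
Reagents that add atoms: none
Why: Tsuji–Trost-type allylic reduction with formate: zerovalent palladium ionises the primary carbonate and the formate complex passes hydride through the metal to the more substituted allyl terminus C7, leaving the C11=C13 methylene. Palladium should sit on the butenolide face opposite the carbocycle, so C7–H ends cis to C6–H (7R); triethylammonium formate is used because a tertiary amine cannot add irreversibly to the new methylene lactone.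

## Compound list

1 | 4-bromofuran-2-carbaldehyde | O=Cc1cc(Br)co1 | starting material
2 | 4-methylfuran-2-carbaldehyde | Cc1coc(C=O)c1 | intermediate
3 | ethyl 2-[bis(2,2,2-trifluoroethoxy)phosphoryl]propanoate | CCOC(=O)C(C)P(=O)(OCC(F)(F)F)OCC(F)(F)F | starting material
4 | potassium 2-[bis(2,2,2-trifluoroethoxy)phosphoryl]-1-ethoxy-1-oxopropan-2-ide (carbanion of 3) | CCOC(=O)[C-](C)P(=O)(OCC(F)(F)F)OCC(F)(F)F.[K+] | intermediate
5 | ethyl (2Z)-2-methyl-3-(4-methylfuran-2-yl)prop-2-enoate | CCOC(=O)/C(C)=C\c1cc(C)co1 | intermediate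
6 | (2Z)-2-methyl-3-(4-methylfuran-2-yl)prop-2-en-1-ol | OC/C(C)=C\c1cc(C)co1 | intermediate
7 | 2-[(1Z)-3-bromo-2-methylprop-1-en-1-yl]-4-methylfuran | BrC/C(C)=C\c1cc(C)co1 | intermediate
8 | 2,2-dimethyl-1,3-dioxan-5-one | CC1(C)OCC(=O)CO1 | starting material
9 | (2S)-2-(methoxymethyl)pyrrolidin-1-amine (SAMP) | COC[C@@H]1CCCN1N | starting material
10 | (2S)-N-(2,2-dimethyl-1,3-dioxan-5-ylidene)-2-(methoxymethyl)pyrrolidin-1-amine | COC[C@@H]1CCCN1N=C1COC(C)(C)OC1 | intermediate
11 | lithium (2,2-dimethyl-4H-1,3-dioxin-5-yl)[(2S)-2-(methoxymethyl)pyrrolidin-1-yl]azanide (azaenolate of 10) | [Li+].COC[C@@H]1CCCN1[N-]C1=COC(C)(C)OC1 | intermediate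
12 | (4S)-N-[(2S)-2-(methoxymethyl)pyrrolidin-1-yl]-2,2-dimethyl-4-[(2Z)-2-methyl-3-(4-methylfuran-2-yl)prop-2-en-1-yl]-1,3-dioxan-5-imine | COC[C@@H]1CCCN1N=C1COC(C)(C)O[C@H]1C/C(C)=C\c1cc(C)co1 | intermediate
13 | (4S)-2,2-dimethyl-4-[(2Z)-2-methyl-3-(4-methylfuran-2-yl)prop-2-en-1-yl]-1,3-dioxan-5-one | CC1(C)OCC(=O)[C@H](C/C(C)=C\c2cc(C)co2)O1 | intermediate
14 | (3S,5Z)-1,3-dihydroxy-5-methyl-6-(4-methylfuran-2-yl)hex-5-en-2-one | OCC(=O)[C@@H](O)C/C(C)=C\c1cc(C)co1 | intermediate
15 | diethyl (2-hydroxyethyl)phosphonate | CCOP(=O)(CCO)OCC | starting material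
16 | diethyl (2-{[tert-butyl(dimethyl)silyl]oxy}ethyl)phosphonate | CCOP(=O)(CCO[Si](C)(C)C(C)(C)C)OCC | intermediate
17 | lithium 2-{[tert-butyl(dimethyl)silyl]oxy}-1-(diethoxyphosphoryl)ethan-1-ide (α-lithio form of 16) | [Li+].CCOP(=O)([CH-]CO[Si](C)(C)C(C)(C)C)OCC | intermediate
18 | 3-{[tert-butyl(dimethyl)silyl]oxy}-2-(diethoxyphosphoryl)propanoic acid (racemic) | CCOP(=O)(OCC)C(CO[Si](C)(C)C(C)(C)C)C(=O)O | intermediate
19 | (3S,5Z)-3-hydroxy-5-methyl-6-(4-methylfuran-2-yl)-2-oxohex-5-en-1-yl 3-{[tert-butyl(dimethyl)silyl]oxy}-2-(diethoxyphosphoryl)propanoate | CCOP(=O)(OCC)C(CO[Si](C)(C)C(C)(C)C)C(=O)OCC(=O)[C@@H](O)C/C(C)=C\c1cc(C)co1 | intermediate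
20 | (2E)-2-methylbut-2-enoyl chloride (tigloyl chloride) | C/C=C(\C)C(=O)Cl | starting material
21 | (3S,5Z)-1-[(3-{[tert-butyl(dimethyl)silyl]oxy}-2-(diethoxyphosphoryl)propanoyl)oxy]-5-methyl-6-(4-methylfuran-2-yl)-2-oxohex-5-en-3-yl (2E)-2-methylbut-2-enoate | CCOP(=O)(OCC)C(CO[Si](C)(C)C(C)(C)C)C(=O)OCC(=O)[C@@H](OC(=O)/C(C)=C/C)C/C(C)=C\c1cc(C)co1 | intermediate
22 | (1S,3Z)-1-[4-({[tert-butyl(dimethyl)silyl]oxy}methyl)-5-oxo-2,5-dihydrofuran-3-yl]-3-methyl-4-(4-methylfuran-2-yl)but-3-en-1-yl (2E)-2-methylbut-2-enoate | Cc1coc(/C=C(/C)C[C@H](OC(=O)/C(C)=C/C)C2=C(CO[Si](C)(C)C(C)(C)C)C(=O)OC2)c1 | intermediate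
23 | (1S,3Z)-1-[4-({[tert-butyl(dimethyl)silyl]oxy}methyl)-5-oxo-2,5-dihydrofuran-3-yl]-3-methyl-4-(5-methyl-2,3,7-trioxabicyclo[2.2.1]hept-5-en-1-yl)but-3-en-1-yl (2E)-2-methylbut-2-enoate | CC1=CC2(/C=C(/C)C[C@H](OC(=O)/C(C)=C/C)C3=C(CO[Si](C)(C)C(C)(C)C)C(=O)OC3)OOC1O2 | intermediate
24 | (1S,3Z,6Z)-1-[4-({[tert-butyl(dimethyl)silyl]oxy}methyl)-5-oxo-2,5-dihydrofuran-3-yl]-3,7-dimethyl-5,8-dioxoocta-3,6-dien-1-yl (2E)-2-methylbut-2-enoate | O=C/C(C)=C\C(=O)/C=C(/C)C[C@H](OC(=O)/C(C)=C/C)C1=C(CO[Si](C)(C)C(C)(C)C)C(=O)OC1 | intermediate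
25 | (4S,6Z,9Z,11S,11aR)-3-({[tert-butyl(dimethyl)silyl]oxy}methyl)-11-hydroxy-6,10-dimethyl-2,8-dioxo-2,4,5,8,11,11a-hexahydrocyclodeca[b]furan-4-yl (2E)-2-methylbut-2-enoate | CC(C)(C)[Si](C)(C)OCC1=C2[C@@H](OC(=O)/C(C)=C/C)C/C(C)=C\C(=O)/C=C(/C)[C@H](O)[C@@H]2OC1=O | intermediate
26 | (4S,6Z,9Z,11S,11aR)-11-hydroxy-3-(hydroxymethyl)-6,10-dimethyl-2,8-dioxo-2,4,5,8,11,11a-hexahydrocyclodeca[b]furan-4-yl (2E)-2-methylbut-2-enoate | OCC1=C2[C@@H](OC(=O)/C(C)=C/C)C/C(C)=C\C(=O)/C=C(/C)[C@H](O)[C@@H]2OC1=O | intermediate
27 | (4S,6Z,9Z,11S,11aR)-11-hydroxy-3-{[(methoxycarbonyl)oxy]methyl}-6,10-dimethyl-2,8-dioxo-2,4,5,8,11,11a-hexahydrocyclodeca[b]furan-4-yl (2E)-2-methylbut-2-enoate | COC(=O)OCC1=C2[C@@H](OC(=O)/C(C)=C/C)C/C(C)=C\C(=O)/C=C(/C)[C@H](O)[C@@H]2OC1=O | intermediate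
28 | (3aR,4S,6Z,9Z,11S,11aR)-11-hydroxy-6,10-dimethyl-3-methylidene-2,8-dioxo-2,3,3a,4,5,8,11,11a-octahydrocyclodeca[b]furan-4-yl (2E)-2-methylbut-2-enoate | C=C1C(=O)O[C@@H]2[C@H]1[C@@H](OC(=O)/C(C)=C/C)C/C(C)=C\C(=O)/C=C(/C)[C@@H]2O | target

## Step count and least certain steps

Total: 17 steps. Longest linear sequence: 14 steps (1 → 2 → 5 → 6 → 7 → 12 → 13 → 14 → 19 → 21 → 22 → 25 → 26 → 27 → 28).

**Step 14 (key step, proposed new method).**
- What may go wrong: competing ene or diene photooxygenation at the furan-conjugated C1=C10 alkene; Z-to-E isomerisation of the oxo-enal by the amine before closure; oligomerisation; intramolecular conjugate addition of the dienolate; loss of water across C5/C6 or 1,6-loss of tiglic acid under base; an unfavourable position of the reversible aldol equilibrium at C5.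
- Fallback (known reactions, kinetic instead of thermodynamic closure): it sets out from 22. The oxidation is run alone (O2, light, tetraphenylporphyrin; Me2S) and 24 is isolated. Treatment with t-BuMe2SiOTf and i-Pr2NEt in CH2Cl2 at 1 mM and −78 °C should convert the butenolide into (1S,3Z,6Z)-1-[5-{[tert-butyl(dimethyl)silyl]oxy}-4-({[tert-butyl(dimethyl)silyl]oxy}methyl)furan-3-yl]-3,7-dimethyl-5,8-dioxoocta-3,6-dien-1-yl (2E)-2-methylbut-2-enoate F1. F1 should close in a silylative vinylogous Mukaiyama aldol reaction onto the silyl-activated aldehyde to give the O11-tert-butyldimethylsilyl ether of 25, F2. HF·pyridine then removes both silyl groups and the route is rejoined at 26. This cycloaldolisation type is established for smaller carbocycles, so the ring size remains the open point.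

**Step 17.**
- What may go wrong: hydride delivery to the wrong face of C7 or to C13; competing ionisation of the allylic tiglate at C8; phosphine-induced isomerisation of the Z enones; O-allylation by the C5 hydroxyl.
- Fallback: it sets out from 26 and avoids palladium and phosphine ligand. Mitsunobu displacement of the primary allylic hydroxyl with 2-nitrobenzenesulfonylhydrazide (PPh3, diethyl azodicarboxylate, THF, −30 °C) should give (4S,6Z,9Z,11S,11aR)-11-hydroxy-6,10-dimethyl-3-{[1-(2-nitrobenzenesulfonyl)hydrazinyl]methyl}-2,8-dioxo-2,4,5,8,11,11a-hexahydrocyclodeca[b]furan-4-yl (2E)-2-methylbut-2-enoate F3. On warming, F3 loses the sulfinic acid to give the allylic diazene F4, and F4 loses N2 in a retro-ene reaction that places hydrogen on C7 and the alkene at C11=C13. The route is rejoined at 28.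

**Step 6 (together with the handling of 7 from step 4).**
- What may go wrong: ionisation of the furan-stabilised allylic bromide with loss of the Z geometry, allylic transposition or polymerisation before alkylation.
- Fallback: it sets out from 10 and attaches the furan after the alkylation. Prop-2-yn-1-ol is carbometalated (MeMgBr, CuI cat.; then I2) to (2Z)-3-iodo-2-methylprop-2-en-1-ol F5, which is converted (CBr4, PPh3) into (1Z)-3-bromo-1-iodo-2-methylprop-1-ene F6. Alkylation of the azaenolate of 10 with F6 gives (4S)-4-[(2Z)-3-iodo-2-methylprop-2-en-1-yl]-N-[(2S)-2-(methoxymethyl)pyrrolidin-1-yl]-2,2-dimethyl-1,3-dioxan-5-imine F7. Oxalic acid hydrolysis gives (4S)-4-[(2Z)-3-iodo-2-methylprop-2-en-1-yl]-2,2-dimethyl-1,3-dioxan-5-one F8. Stille coupling of F8 with tributyl(4-methylfuran-2-yl)stannane F9 (Pd2(dba)3, AsPh3, CuI, DMF, rt) rejoins the route at 13. F9 would come from 3-methylfuran by metalation at the unhindered α-carbon with lithium 2,2,6,6-tetramethylpiperidide and Bu3SnCl, freed from its regioisomer.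

**Step 13.**
- What may go wrong: epimerisation at C8, which is α to the ketone and carries an acyloxy group, before the ring closes; elimination of silanolate from the phosphonate carbanion.
- Fallback: it sets out from 19 and introduces the tiglate after ring formation. Et3SiOTf and 2,6-lutidine give the C3 O-triethylsilyl ether of 19, F13, whose α-proton is less acidic. The same LiCl/i-Pr2NEt closure gives 4-({[tert-butyl(dimethyl)silyl]oxy}methyl)-3-{(1S,3Z)-3-methyl-4-(4-methylfuran-2-yl)-1-[(triethylsilyl)oxy]but-3-en-1-yl}furan-2(5H)-one F14. PPTS in MeOH at 0 °C frees the secondary alcohol F15, and acylation with 20 (pyridine, DMAP) rejoins the route at 22.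

**Step 11.**
- What may go wrong: incomplete discrimination between the primary and the secondary hydroxyl, leading to double acylation or acyl migration.
- Fallback: it sets out from 14 and differentiates the hydroxyls by protection. Et3SiCl and imidazole at −78 °C give (3S,5Z)-3-hydroxy-5-methyl-6-(4-methylfuran-2-yl)-1-[(triethylsilyl)oxy]hex-5-en-2-one F10. Acylation with 20 gives the C3 tiglate F11. HF·pyridine frees the primary alcohol, (3S,5Z)-1-hydroxy-5-methyl-6-(4-methylfuran-2-yl)-2-oxohex-5-en-3-yl (2E)-2-methylbut-2-enoate F12. Coupling of F12 with 18 (DCC, DMAP) rejoins the route at 21.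

## Further compounds

F1 | step 14 | (1S,3Z,6Z)-1-[5-{[tert-butyl(dimethyl)silyl]oxy}-4-({[tert-butyl(dimethyl)silyl]oxy}methyl)furan-3-yl]-3,7-dimethyl-5,8-dioxoocta-3,6-dien-1-yl (2E)-2-methylbut-2-enoate | O=C/C(C)=C\C(=O)/C=C(/C)C[C@H](OC(=O)/C(C)=C/C)c1coc(O[Si](C)(C)C(C)(C)C)c1CO[Si](C)(C)C(C)(C)C
F2 | step 14 | (4S,6Z,9Z,11S,11aR)-11-{[tert-butyl(dimethyl)silyl]oxy}-3-({[tert-butyl(dimethyl)silyl]oxy}methyl)-6,10-dimethyl-2,8-dioxo-2,4,5,8,11,11a-hexahydrocyclodeca[b]furan-4-yl (2E)-2-methylbut-2-enoate | CC(C)(C)[Si](C)(C)OCC1=C2[C@@H](OC(=O)/C(C)=C/C)C/C(C)=C\C(=O)/C=C(/C)[C@H](O[Si](C)(C)C(C)(C)C)[C@@H]2OC1=O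
F3 | step 17 | (4S,6Z,9Z,11S,11aR)-11-hydroxy-6,10-dimethyl-3-{[1-(2-nitrobenzenesulfonyl)hydrazinyl]methyl}-2,8-dioxo-2,4,5,8,11,11a-hexahydrocyclodeca[b]furan-4-yl (2E)-2-methylbut-2-enoate | NN(CC1=C2[C@@H](OC(=O)/C(C)=C/C)C/C(C)=C\C(=O)/C=C(/C)[C@H](O)[C@@H]2OC1=O)S(=O)(=O)c1ccccc1[N+](=O)[O-]
F4 | step 17 | (4S,6Z,9Z,11S,11aR)-3-(diazenylmethyl)-11-hydroxy-6,10-dimethyl-2,8-dioxo-2,4,5,8,11,11a-hexahydrocyclodeca[b]furan-4-yl (2E)-2-methylbut-2-enoate | N=NCC1=C2[C@@H](OC(=O)/C(C)=C/C)C/C(C)=C\C(=O)/C=C(/C)[C@H](O)[C@@H]2OC1=O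
F5 | step 6 | (2Z)-3-iodo-2-methylprop-2-en-1-ol | OC/C(C)=C\I
F6 | step 6 | (1Z)-3-bromo-1-iodo-2-methylprop-1-ene | BrC/C(C)=C\I
F7 | step 6 | (4S)-4-[(2Z)-3-iodo-2-methylprop-2-en-1-yl]-N-[(2S)-2-(methoxymethyl)pyrrolidin-1-yl]-2,2-dimethyl-1,3-dioxan-5-imine | COC[C@@H]1CCCN1N=C1COC(C)(C)O[C@H]1C/C(C)=C\I
F8 | step 6 | (4S)-4-[(2Z)-3-iodo-2-methylprop-2-en-1-yl]-2,2-dimethyl-1,3-dioxan-5-one | CC1(C)OCC(=O)[C@H](C/C(C)=C\I)O1
F9 | step 6 | tributyl(4-methylfuran-2-yl)stannane | CCCC[Sn](CCCC)(CCCC)c1cc(C)co1
F10 | step 11 | (3S,5Z)-3-hydroxy-5-methyl-6-(4-methylfuran-2-yl)-1-[(triethylsilyl)oxy]hex-5-en-2-one | CC[Si](CC)(CC)OCC(=O)[C@@H](O)C/C(C)=C\c1cc(C)co1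
F11 | step 11 | (3S,5Z)-5-methyl-6-(4-methylfuran-2-yl)-2-oxo-1-[(triethylsilyl)oxy]hex-5-en-3-yl (2E)-2-methylbut-2-enoate | CC[Si](CC)(CC)OCC(=O)[C@@H](OC(=O)/C(C)=C/C)C/C(C)=C\c1cc(C)co1
F12 | step 11 | (3S,5Z)-1-hydroxy-5-methyl-6-(4-methylfuran-2-yl)-2-oxohex-5-en-3-yl (2E)-2-methylbut-2-enoate | OCC(=O)[C@@H](OC(=O)/C(C)=C/C)C/C(C)=C\c1cc(C)co1
F13 | step 13 | (3S,5Z)-5-methyl-6-(4-methylfuran-2-yl)-2-oxo-3-[(triethylsilyl)oxy]hex-5-en-1-yl 3-{[tert-butyl(dimethyl)silyl]oxy}-2-(diethoxyphosphoryl)propanoate | CCOP(=O)(OCC)C(CO[Si](C)(C)C(C)(C)C)C(=O)OCC(=O)[C@@H](O[Si](CC)(CC)CC)C/C(C)=C\c1cc(C)co1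
F14 | step 13 | 4-({[tert-butyl(dimethyl)silyl]oxy}methyl)-3-{(1S,3Z)-3-methyl-4-(4-methylfuran-2-yl)-1-[(triethylsilyl)oxy]but-3-en-1-yl}furan-2(5H)-one | Cc1coc(/C=C(/C)C[C@H](O[Si](CC)(CC)CC)C2=C(CO[Si](C)(C)C(C)(C)C)C(=O)OC2)c1
F15 | step 13 | 4-({[tert-butyl(dimethyl)silyl]oxy}methyl)-3-[(1S,3Z)-1-hydroxy-3-methyl-4-(4-methylfuran-2-yl)but-3-en-1-yl]furan-2(5H)-one | Cc1coc(/C=C(/C)C[C@H](O)C2=C(CO[Si](C)(C)C(C)(C)C)C(=O)OC2)c1
A1 | alternative 1 | (3aS,4Z,7Z,10E,11aR)-2,2,4,8-tetramethyl-3a,9-dihydro-2H-cyclodeca[d][1,3]dioxol-6(11aH)-one (ten-membered Z,Z-dienone, C5/C6 cis-diol acetonide, E C7=C8 alkene) | O=C1/C=C(/C)C/C=C/[C@H]2OC(C)(C)O[C@H]2/C(C)=C\1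
A2 | alternative 2 | (3aR,4S,6Z,9Z,11S,11aR)-4-hydroxy-6,10-dimethyl-3-methylidene-11-[(triethylsilyl)oxy]-3a,4,5,11a-tetrahydrocyclodeca[b]furan-2,8(3H,11H)-dione | C=C1C(=O)O[C@@H]2[C@H]1[C@@H](O)C/C(C)=C\C(=O)/C=C(/C)[C@@H]2O[Si](CC)(CC)CC
A3 | alternative 3 | (3aR,4S,6Z,9Z,11S,11aR)-6,10-dimethyl-3-methylidene-2,8-dioxo-11-[(triethylsilyl)oxy]-2,3,3a,4,5,8,11,11a-octahydrocyclodeca[b]furan-4-yl (2E)-2-methylbut-2-enoate | C=C1C(=O)O[C@@H]2[C@H]1[C@@H](OC(=O)/C(C)=C/C)C/C(C)=C\C(=O)/C=C(/C)[C@@H]2O[Si](CC)(CC)CC
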